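## The problem

The target, 5-[(8Z,12S,14Z)-12-hydroxyheptadeca-8,14-dien-1-yl]benzene-1,3-diol (21), has no ring to build beyond a resorcinol that can be bought, so the task is the assembly of one unbranched C17 chain (C1' at the ring to C17') on C5 of the arene. The chain holds two isolated Z alkenes, C8'=C9' and C14'=C15', and a single stereocentre, the S carbinol C12'. Because C12' is the only stereocentre, nothing in the molecule can control it; its configuration must come from a reagent, a catalyst or a stereocentre that is consumed, and the two alkene geometries must be set separately unless one can be tied to C12'. The free resorcinol is acidic, electron-rich and easily oxidised, so it must be masked through all organometallic and ylide chemistry, and the mask must come off without hydrogenation, strong Lewis acid or oxidant, which would endanger the Z alkenes or the homoallylic alcohol. The homoallylic alcohol can ionise, enter Prins chemistry or let its alkene migrate under acid, so any late acid must be catalytic and mild. The enabling feature is that C12' is homoallylic to the Z-C14'=C15' alkene: the array C12'(OH)–C13'H2–C14'H=C15'H–C16'H2–C17'H3 is the linear adduct of a pent-2-enyl group to a C12' aldehyde, and a 2-oxonia-Cope transfer from a branched homoallylic alcohol delivers exactly this array, with alkene geometry and carbinol configuration fixed by one chair. The other alkene, C8'=C9', has methylene groups on both sides and lies three carbons from C12', which suits an unstabilised Wittig reaction that leaves C12' at the ester oxidation level.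

## Retrosynthesis

**21 to 20.** The two aryl O–Si bonds are cut last. Silyl ethers are preferred to methyl or benzyl ethers, whose removal needs boron halides or hydrogen, and to acetals, whose acidic removal would free an aldehyde beside a resorcinol and a homoallylic alcohol. Triisopropylsilyl is chosen over smaller silyl groups because aryl silyl ethers are base-labile and 20 is reached through an aqueous phosphate coupling and an amide-base olefination. The forward step asks only that fluoride cleave two aryl silyl ethers in the presence of a free secondary alcohol.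

**20 to 11 and 17.** The C12'–C13' bond is cut. The C14'=C15' alkene is traced back to the vinyl group of the branched donor (3R,4R)-alcohol 17, and C12' to the carbonyl carbon of the achiral aldehyde 11. Three neighbouring cuts are weaker. Cutting C11'–C12' needs a C12' organometallic and leaves the Z alkene to be sourced separately. An olefination at C14'=C15' would need a β-hydroxy aldehyde that eliminates readily. Direct addition of a pentenyl metal to 11 gives the branched adduct, not the linear one. The sigmatropic transfer uses that last fact: the branched adduct is made on a cheap aldehyde and its allyl unit is then passed to 11 with transposition. Aldehyde 11 has no stereocentre and 17 is a C9 alcohol made in one step. The forward reaction must pass through a single chair (via 18 and 19) so that Z geometry and S configuration arrive together. It must close no ring, spare the aryl silyl ethers and the C8'=C9' alkene, and not let the released aldehyde 13 outcompete 11.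

**17 to 12 and 13.** The C3–C4 bond of 17 is cut to give (Z)-pent-2-ene 12, as its allyl anion 14, and isobutyraldehyde 13. The syn relationship comes from the Z geometry of the allylborane 15 through a closed chair; the absolute configuration comes from the chiral ligands on boron, carried through borinate 16. Aldehyde 13 is chosen because it is the fragment the key step releases: it is cheap, volatile and α-branched, so its isopropyl group is a reliable equatorial anchor in the later chair.

**11 to 9, then to 6 and 7.** The aldehyde is taken back to methyl ester 9 (through the tetrahedral intermediate 10), so that the air-sensitive γ,δ-unsaturated aldehyde is unveiled one step before use. The C8'=C9' bond is then cut by a Wittig disconnection into ylide 8, from phosphonium salt 6, and methyl 4-oxobutanoate 7. An alkyne semireduction would give the same alkene with more steps, and cross-metathesis gives no dependable Z control between two unbiased alkyl partners. The forward reaction must be Z-selective and must prefer the aldehyde of 7 to its ester.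

**6 to 5, then to 2 and 3.** The C8'–P bond is cut to bromide 5. The C(aryl)–C1' bond is cut to aryl bromide 2 and the alkylborane 4 derived from 8-bromooct-1-ene 3. This sp2–sp3 coupling delivers the eight-carbon spacer and the bromide handle in one operation. Acylation–deoxygenation or benzylic alkylation would need more steps. The forward reaction must engage the aryl C–Br bond and leave the primary alkyl C–Br bond alone.

**2 to 1.** Two O–Si bonds are cut to commercial 5-bromoresorcinol 1.

## Roads not taken

Alternative 1: No chain bond is cut. The whole chain with both Z alkenes is bought as α-linolenic acid A1 and is hydrated by a fatty acid 13-hydratase across its C12=C13 alkene only, which gives (9Z,13S,15Z)-13-hydroxyoctadeca-9,15-dienoic acid A2 with the new C13–O bond in the S configuration. The carboxyl carbon of A2 then has to become the ipso carbon of the resorcinol, for example by chain extension to the methyl enone A3 followed by Michael–Claisen annulation with a malonic ester, decarboxylation and dehydrogenation.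
- Merits: one catalytic step sets C12', both alkene geometries come from nature with full purity, and no protecting group is needed up to A2. In stereocontrol and in raw-material economy this road is better than the chosen plan.
- Weak points: it depends on a specific hydratase and on a dilute biotransformation. The annulation needs five or six steps. The final aromatisation of the cyclic 1,3-diketone calls for halogenation–elimination or dehydrogenation in the presence of two Z alkenes and a secondary alcohol.
- Comparison: the chosen plan buys the arene, uses only ordinary laboratory operations, never exposes the alkenes to an oxidant, and is no longer overall.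

Alternative 2: The C11'–C12' bond is cut. Leaf alcohol A4 is converted into its N,N-diisopropylcarbamate A5 and this is deprotonated at C12' by a sec-alkyllithium–chiral diamine base. The lithiated carbon captures the homoallylic pinacol boronic ester A6 and 1,2-migration of the C11' alkyl group from boron to carbon with loss of carbamate gives the secondary boronic ester A7 as the product of the key step. Oxidation of the C–B bond and acetal removal follow.
- Merits: the configuration at C12' is reagent-controlled and independent of any alkene geometry, and the Z-C14'=C15' alkene is bought with A4 and never put at risk. In stereochemical robustness this road is at least as good as the chosen one.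
- Weak points: it needs a stoichiometric chiral diamine and cryogenic organolithium chemistry. A6 needs about three steps beyond the intermediate that becomes aldehyde 11. Two steps follow the key step, and acidic removal of the methoxymethyl groups of A7 sets free a one-carbon electrophile next to a nucleophilic resorcinol and a homoallylic alcohol.
- Comparison: the chosen plan is some three steps shorter, uses the aldehyde oxidation level directly, and makes stereocentre and alkene in one operation.

Alternative 3: The C7'–C8' and C9'–C10' bonds are cut. The 7-arylheptyl bromide A8 is converted into its lithium diorganocuprate A9 which adds syn across acetylene A10 to form the C7'–C8' bond. The Z-alkenyl–copper bond so formed is alkylated at C9' by the chiral primary iodide A11 to give the fully protected target A12 in one flask.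
- Merits: syn carbometalation gives a geometrically purer C8'=C9' alkene than a Wittig reaction can promise, and three fragments are joined in one flask. On that alkene this road is better.
- Weak points: the C12' stereocentre and the C14'=C15' alkene are only moved into A11, which needs its own asymmetric step and several functional-group changes. Half of the valuable alkyl fragment on copper in A9 is normally not transferred. Two kinds of protecting group must be removed from A12 at the end.
- Comparison: the chosen plan creates C12' and C14'=C15' in the key step and keeps an alkyne-based fallback for C8'=C9'.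

Key step: step 7

Remark on the chemistry: the (Z)-pent-2-enylborane carrying isopinocampheyl groups from (+)-α-pinene is assumed to attack the Si face of 13, as the corresponding (Z)-crotyl reagent does, which corresponds to (3R,4R)-17; should the first batch prove antipodal, the reagent from (−)-α-pinene would be used.

## Route

Step 1
Reactants: 1 5-bromoresorcinol
Product: 2 1-bromo-3,5-bis(triisopropylsilyloxy)benzene
Conditions: TIPSCl (2.3 equiv), imidazole (5 equiv), DMF, 0 °C → rt
Reagents that add atoms: triisopropylsilyl chloride, CC(C)[Si](Cl)(C(C)C)C(C)C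
Why: Silylation of phenols with a silyl chloride and imidazole; the bulky aryl TIPS ethers should tolerate the aqueous phosphate of step 2, the amide base of step 4 and the sulfonic acid of step 7, yet fall to fluoride.

Step 2
Reactants: 2 1-bromo-3,5-bis(triisopropylsilyloxy)benzene; 3 8-bromooct-1-ene
Product: 5 1-(8-bromooctyl)-3,5-bis(triisopropylsilyloxy)benzene, via alkylborane 4 (not isolated)
Conditions: 3 (1.3 equiv), 9-BBN (1.35 equiv), THF, 0 °C → rt; then 2, Pd(dppf)Cl2 (3 mol %), K3PO4 (3 M aq, 3 equiv), DMF, 50 °C
Reagents that add atoms: none
Why: Anti-Markovnikov hydroboration of the terminal alkene gives 4, which undergoes B-alkyl Suzuki–Miyaura coupling with 2; zerovalent palladium inserts into the aryl C–Br bond far faster than into an unactivated primary C–Br bond, so the alkyl bromide should be carried through as the handle for step 3.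

Step 3
Reactants: 5 1-(8-bromooctyl)-3,5-bis(triisopropylsilyloxy)benzene
Product: 6 {8-[3,5-bis(triisopropylsilyloxy)phenyl]octyl}triphenylphosphonium bromide
Conditions: PPh3 (1.5 equiv), MeCN, reflux
Reagents that add atoms: triphenylphosphine, c1ccc(cc1)P(c1ccccc1)c1ccccc1
Why: SN2 quaternisation of a triarylphosphine by a primary alkyl bromide under neutral conditions that leave the aryl silyl ethers untouched.

Step 4
Reactants: 6 {8-[3,5-bis(triisopropylsilyloxy)phenyl]octyl}triphenylphosphonium bromide; 7 methyl 4-oxobutanoate
Product: 9 methyl (4Z)-12-[3,5-bis(triisopropylsilyloxy)phenyl]dodec-4-enoate, via ylide 8 (not isolated)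
Conditions: NaN(SiMe3)2 (1.15 equiv), THF, −78 → 0 °C; then 7 (1.0 equiv), −78 °C → rt
Reagents that add atoms: none
Why: Wittig olefination of the unstabilised ylide 8 under lithium-free conditions, where kinetic formation of the cis-oxaphosphetane should give the Z alkene; at low temperature the ylide adds to the aldehyde of 7 much faster than to its ester.

Step 5
Reactants: 9 methyl (4Z)-12-[3,5-bis(triisopropylsilyloxy)phenyl]dodec-4-enoate
Product: 11 (4Z)-12-[3,5-bis(triisopropylsilyloxy)phenyl]dodec-4-enal, via aluminium hemiacetal 10 (not isolated)
Conditions: i-Bu2AlH (1.05 equiv), CH2Cl2, −78 °C; MeOH, then aq potassium sodium tartrate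
Reagents that add atoms: none
Why: Partial reduction of a methyl ester by i-Bu2AlH; the tetrahedral intermediate 10 is stable at −78 °C and should collapse to the aldehyde only on work-up, while the isolated alkene and the aryl silyl ethers are inert to the hydride.

Step 6
Reactants: 12 (Z)-pent-2-ene; 13 isobutyraldehyde
Product: 17 (3R,4R)-4-ethyl-2-methylhex-5-en-3-ol, via pentenylpotassium 14 (not isolated), via pentenylborane 15 (not isolated), via borinate 16 (not isolated)
Conditions: 12 (2 equiv), KOt-Bu, n-BuLi, THF, −78 → −45 → −78 °C; (−)-B-methoxydiisopinocampheylborane [from (+)-α-pinene], −78 °C; BF3·OEt2, then 13, −78 °C; NaOH, H2O2, 0 °C → rt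
Reagents that add atoms: none
Why: Asymmetric allylboration with a γ-substituted allylborane of the (Z)-crotyl type: metalation of the methyl group of 12 gives the Z-configured allylpotassium 14, and boron capture with methoxide abstraction gives 15, which adds to 13 through a closed Zimmerman–Traxler chair. The Z geometry of 15 should translate into the syn relationship of C3 and C4, and the isopinocampheyl groups should direct attack to the Si face of the aldehyde, setting C3 as R and thereby C4 as R; oxidative work-up of 16 frees the alcohol.

Step 7
Reactants: 11 (4Z)-12-[3,5-bis(triisopropylsilyloxy)phenyl]dodec-4-enal; 17 (3R,4R)-4-ethyl-2-methylhex-5-en-3-ol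
Product: 20 (3Z,6S,9Z)-17-[3,5-bis(triisopropylsilyloxy)phenyl]heptadeca-3,9-dien-6-ol, via oxocarbenium ion 18 (not isolated), via rearranged oxocarbenium ion 19 (not isolated)
Conditions: 17 (3 equiv), (1S)-(+)-10-camphorsulfonic acid (10 mol %), CH2Cl2, 0 °C → rt
Reagents that add atoms: none
Why: Acid-catalysed condensation of 11 with the secondary alcohol 17 should give the (E)-oxocarbenium ion 18, which undergoes a cationic [3,3]-sigmatropic shift (2-oxonia-Cope rearrangement, the mechanism of the known acid-catalysed allyl and crotyl transfers from branched homoallylic alcohols) to the isomeric ion 19; the water formed in the condensation then hydrolyses 19 to 20 and isobutyraldehyde 13. The shift forms the C12'–C13' bond from the terminal vinyl carbon of the donor, breaks the donor C3–C4 bond and moves the alkene to C14'=C15'; no ring is closed, because the sulfonate counter-ion does not trap the cyclic cation that a Prins pathway would require. In the chair transition state the isopropyl group of the donor and the C11' chain of the (E)-oxocarbenium unit are equatorial; isopropyl and ethyl are cis on this chair in the syn donor, so ethyl is forced axial and the new alkene should be Z. The same chair fixes which face of the oxocarbenium carbon bonds to the vinyl terminus, so the R configuration of the donor carbinol carbon is transferred to C12' as S; the one stereocentre of 20 is thus controlled by C3 of 17 and its syn relationship to C4. Geometry and configuration are coupled: the competing chair with axial isopropyl would give the E alkene together with the R carbinol, and it is disfavoured by the diaxial strain of the branched group. The step needs the donor to serve 11 and not the released 13, which the excess of the cheap donor secures, and it needs the C8'=C9' alkene to stay out, which its position secures because only a four- or five-membered closure onto C12' would be possible. The exchange of a branched alcohol with a terminal alkene for a linear alcohol with an internal alkene drives the reaction, and the aryl TIPS ethers and both alkenes should tolerate catalytic sulfonic acid in dichloromethane.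

Step 8
Reactants: 20 (3Z,6S,9Z)-17-[3,5-bis(triisopropylsilyloxy)phenyl]heptadeca-3,9-dien-6-ol
Product: 21 5-[(8Z,12S,14Z)-12-hydroxyheptadeca-8,14-dien-1-yl]benzene-1,3-diol
Conditions: Bu4NF (2.5 equiv), AcOH (2.5 equiv), THF, 0 °C → rt
Reagents that add atoms: none
Why: Fluoride-induced cleavage of aryl silyl ethers, driven by Si–F bond formation with a phenoxide leaving group; acetic acid keeps the medium near neutral, and the secondary alcohol, both Z alkenes and C12' are not touched.

## Compound list

1 | 5-bromoresorcinol (5-bromobenzene-1,3-diol) | Oc1cc(O)cc(Br)c1 | starting material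
2 | 1-bromo-3,5-bis(triisopropylsilyloxy)benzene | Brc1cc(O[Si](C(C)C)(C(C)C)C(C)C)cc(O[Si](C(C)C)(C(C)C)C(C)C)c1 | intermediate
3 | 8-bromooct-1-ene | C=CCCCCCCBr | starting material
4 | 9-(8-bromooctyl)-9-borabicyclo[3.3.1]nonane | BrCCCCCCCCB1C2CCCC1CCC2 | intermediate
5 | 1-(8-bromooctyl)-3,5-bis(triisopropylsilyloxy)benzene | BrCCCCCCCCc1cc(O[Si](C(C)C)(C(C)C)C(C)C)cc(O[Si](C(C)C)(C(C)C)C(C)C)c1 | intermediate
6 | {8-[3,5-bis(triisopropylsilyloxy)phenyl]octyl}triphenylphosphonium bromide | [Br-].c1ccccc1[P+](c1ccccc1)(c1ccccc1)CCCCCCCCc1cc(O[Si](C(C)C)(C(C)C)C(C)C)cc(O[Si](C(C)C)(C(C)C)C(C)C)c1 | intermediate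
7 | methyl 4-oxobutanoate | COC(=O)CCC=O | starting material
8 | {8-[3,5-bis(triisopropylsilyloxy)phenyl]octylidene}triphenylphosphorane | c1ccccc1P(c1ccccc1)(c1ccccc1)=CCCCCCCCc1cc(O[Si](C(C)C)(C(C)C)C(C)C)cc(O[Si](C(C)C)(C(C)C)C(C)C)c1 | intermediate
9 | methyl (4Z)-12-[3,5-bis(triisopropylsilyloxy)phenyl]dodec-4-enoate | COC(=O)CC/C=C\CCCCCCCc1cc(O[Si](C(C)C)(C(C)C)C(C)C)cc(O[Si](C(C)C)(C(C)C)C(C)C)c1 | intermediate
10 | diisobutyl{[(4Z)-12-[3,5-bis(triisopropylsilyloxy)phenyl]-1-methoxydodec-4-en-1-yl]oxy}alumane (hemiacetal carbon unassigned) | COC(CC/C=C\CCCCCCCc1cc(O[Si](C(C)C)(C(C)C)C(C)C)cc(O[Si](C(C)C)(C(C)C)C(C)C)c1)O[Al](CC(C)C)CC(C)C | intermediate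
11 | (4Z)-12-[3,5-bis(triisopropylsilyloxy)phenyl]dodec-4-enal | O=CCC/C=C\CCCCCCCc1cc(O[Si](C(C)C)(C(C)C)C(C)C)cc(O[Si](C(C)C)(C(C)C)C(C)C)c1 | intermediate
12 | (Z)-pent-2-ene | C/C=C\CC | starting material
13 | isobutyraldehyde (2-methylpropanal) | CC(C)C=O | starting material
14 | (Z)-pent-2-enylpotassium | [K+].[CH2-]/C=C\CC | intermediate
15 | B-[(Z)-pent-2-enyl]diisopinocampheylborane (isopinocampheyl groups from (+)-α-pinene) | CC/C=C\CB([C@@H]1C[C@@H]2C[C@H]([C@H]1C)C2(C)C)[C@@H]1C[C@@H]2C[C@H]([C@H]1C)C2(C)C | intermediate
16 | (3R,4R)-4-ethyl-2-methylhex-5-en-3-yl diisopinocampheylborinate | C=C[C@@H](CC)[C@H](OB([C@@H]1C[C@@H]2C[C@H]([C@H]1C)C2(C)C)[C@@H]1C[C@@H]2C[C@H]([C@H]1C)C2(C)C)C(C)C | intermediate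
17 | (3R,4R)-4-ethyl-2-methylhex-5-en-3-ol | C=C[C@@H](CC)[C@H](O)C(C)C | intermediate
18 | (E)-oxocarbenium ion from 11 and 17 (cation, camphorsulfonate counter-ion) | C=C[C@@H](CC)[C@H](/[O+]=C/CC/C=C\CCCCCCCc1cc(O[Si](C(C)C)(C(C)C)C(C)C)cc(O[Si](C(C)C)(C(C)C)C(C)C)c1)C(C)C | intermediate
19 | rearranged oxocarbenium ion, the O-(2-methylpropylidene) oxonium of 20 (cation, camphorsulfonate counter-ion) | CC/C=C\C[C@@H](/[O+]=C/C(C)C)CC/C=C\CCCCCCCc1cc(O[Si](C(C)C)(C(C)C)C(C)C)cc(O[Si](C(C)C)(C(C)C)C(C)C)c1 | intermediate
20 | (3Z,6S,9Z)-17-[3,5-bis(triisopropylsilyloxy)phenyl]heptadeca-3,9-dien-6-ol | CC/C=C\C[C@@H](O)CC/C=C\CCCCCCCc1cc(O[Si](C(C)C)(C(C)C)C(C)C)cc(O[Si](C(C)C)(C(C)C)C(C)C)c1 | intermediate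
21 | 5-[(8Z,12S,14Z)-12-hydroxyheptadeca-8,14-dien-1-yl]benzene-1,3-diol | CC/C=C\C[C@@H](O)CC/C=C\CCCCCCCc1cc(O)cc(O)c1 | target

## Step count and risks

Total step count: 8. Longest linear sequence: 7 (steps 1, 2, 3, 4, 5, 7, 8); step 6 is a one-step branch.

**Step 7 (key step).** The most likely failure is loss of stereochemical fidelity. The competing chair, or reversible return of the product to the oxocarbenium manifold, would bring Z-to-E drift together with erosion at C12', because the two are coupled. The released aldehyde 13 may also consume donor, and the oxocarbenium ion could attack the electron-rich arene. The fallback abandons the sigmatropic transfer and sets out from 11. Enantioselective propargylation with allenylboronic acid pinacol ester under a chiral BINOL-derived phosphoric acid (the (R)-catalyst is expected to direct Re-face attack) would give (4S,7Z)-15-[3,5-bis(triisopropylsilyloxy)phenyl]pentadec-7-en-1-yn-4-ol F1. Double deprotonation with n-BuLi and C-ethylation of the acetylide terminus with iodoethane would give (6S,9Z)-17-[3,5-bis(triisopropylsilyloxy)phenyl]heptadec-9-en-3-yn-6-ol F2. Semihydrogenation over Pd/CaCO3 poisoned with Pb(OAc)2 and quinoline would return to the route at 20.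

**Step 6.** Metalation of 12 at C4 instead of the methyl group, Z/E equilibration of 14 on warming, or a 1,3-boron shift in 15 would lower the syn selectivity. The enantio-induction may be lower than in the crotyl case, and the product is volatile. The fallback is an auxiliary-controlled aldol route that sets out from 13. N-Acylation of (4S)-4-benzyloxazolidin-2-one with butanoyl chloride would give (4S)-4-benzyl-3-butanoyloxazolidin-2-one F3. Its dibutylboron Z-enolate (Bu2BOTf, i-Pr2NEt) would add to 13 through the chair of the auxiliary-controlled boron syn-aldol reaction to give (4S)-4-benzyl-3-[(2S,3R)-2-ethyl-3-hydroxy-4-methylpentanoyl]oxazolidin-2-one F4. Silylation (TBSOTf, 2,6-lutidine) would give (4S)-4-benzyl-3-[(2S,3R)-3-(tert-butyldimethylsilyloxy)-2-ethyl-4-methylpentanoyl]oxazolidin-2-one F5. LiBH4 would release the auxiliary and give (2R,3R)-3-(tert-butyldimethylsilyloxy)-2-ethyl-4-methylpentan-1-ol F6. Dess–Martin oxidation would give (2S,3R)-3-(tert-butyldimethylsilyloxy)-2-ethyl-4-methylpentanal F7. Wittig methylenation (Ph3PCH3Br, KOt-Bu) would give tert-butyl{[(3R,4R)-4-ethyl-2-methylhex-5-en-3-yl]oxy}dimethylsilane F8. Bu4NF would then return to the route at 17.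

**Step 2.** The alkylborane may undergo protodeboronation and the alkylpalladium intermediate β-hydride elimination. The primary C–Br bond may be hydrolysed or slowly engaged by palladium, and warm aqueous phosphate may cause partial desilylation. The fallback avoids alkylboranes and aqueous base and sets out from 2. Sonogashira coupling with oct-7-yn-1-ol (Pd(PPh3)2Cl2, CuI, Et3N) would give 8-[3,5-bis(triisopropylsilyloxy)phenyl]oct-7-yn-1-ol F9. Hydrogenation over Pd/C would give 8-[3,5-bis(triisopropylsilyloxy)phenyl]octan-1-ol F10. Appel bromination (CBr4, PPh3) would return to the route at 5.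

**Step 4.** Z selectivity may erode if oxaphosphetane equilibration sets in, and the E isomer of this lipophilic ester would be hard to remove. The basic ylide may also enolise aldehyde 7. The fallback builds the alkene by alkyne semireduction and sets out from 2. B-Alkyl Suzuki coupling of 2 with 7-bromohept-1-ene, hydroborated beforehand with 9-BBN, would give 1-(7-bromoheptyl)-3,5-bis(triisopropylsilyloxy)benzene F11. Alkylation of doubly lithiated pent-4-yn-1-ol (n-BuLi, THF/DMPU) at its acetylide carbon with this bromide would give 12-[3,5-bis(triisopropylsilyloxy)phenyl]dodec-4-yn-1-ol F12. Semihydrogenation over Pd/CaCO3 poisoned with Pb(OAc)2 would give (4Z)-12-[3,5-bis(triisopropylsilyloxy)phenyl]dodec-4-en-1-ol F13. Dess–Martin oxidation would return to the route at 11.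

## Further compounds

F1 | step 7 | (4S,7Z)-15-[3,5-bis(triisopropylsilyloxy)phenyl]pentadec-7-en-1-yn-4-ol | C#CC[C@@H](O)CC/C=C\CCCCCCCc1cc(O[Si](C(C)C)(C(C)C)C(C)C)cc(O[Si](C(C)C)(C(C)C)C(C)C)c1
F2 | step 7 | (6S,9Z)-17-[3,5-bis(triisopropylsilyloxy)phenyl]heptadec-9-en-3-yn-6-ol | CCC#CC[C@@H](O)CC/C=C\CCCCCCCc1cc(O[Si](C(C)C)(C(C)C)C(C)C)cc(O[Si](C(C)C)(C(C)C)C(C)C)c1
F3 | step 6 | (4S)-4-benzyl-3-butanoyloxazolidin-2-one | CCCC(=O)N1[C@@H](Cc2ccccc2)COC1=O
F4 | step 6 | (4S)-4-benzyl-3-[(2S,3R)-2-ethyl-3-hydroxy-4-methylpentanoyl]oxazolidin-2-one | O=C(N1[C@@H](Cc2ccccc2)COC1=O)[C@@H](CC)[C@H](O)C(C)C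
F5 | step 6 | (4S)-4-benzyl-3-[(2S,3R)-3-(tert-butyldimethylsilyloxy)-2-ethyl-4-methylpentanoyl]oxazolidin-2-one | O=C(N1[C@@H](Cc2ccccc2)COC1=O)[C@@H](CC)[C@H](O[Si](C)(C)C(C)(C)C)C(C)C
F6 | step 6 | (2R,3R)-3-(tert-butyldimethylsilyloxy)-2-ethyl-4-methylpentan-1-ol | OC[C@@H](CC)[C@H](O[Si](C)(C)C(C)(C)C)C(C)C
F7 | step 6 | (2S,3R)-3-(tert-butyldimethylsilyloxy)-2-ethyl-4-methylpentanal | O=C[C@@H](CC)[C@H](O[Si](C)(C)C(C)(C)C)C(C)C
F8 | step 6 | tert-butyl{[(3R,4R)-4-ethyl-2-methylhex-5-en-3-yl]oxy}dimethylsilane | C=C[C@@H](CC)[C@H](O[Si](C)(C)C(C)(C)C)C(C)C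
F9 | step 2 | 8-[3,5-bis(triisopropylsilyloxy)phenyl]oct-7-yn-1-ol | OCCCCCCC#Cc1cc(O[Si](C(C)C)(C(C)C)C(C)C)cc(O[Si](C(C)C)(C(C)C)C(C)C)c1
F10 | step 2 | 8-[3,5-bis(triisopropylsilyloxy)phenyl]octan-1-ol | OCCCCCCCCc1cc(O[Si](C(C)C)(C(C)C)C(C)C)cc(O[Si](C(C)C)(C(C)C)C(C)C)c1
F11 | step 4 | 1-(7-bromoheptyl)-3,5-bis(triisopropylsilyloxy)benzene | BrCCCCCCCc1cc(O[Si](C(C)C)(C(C)C)C(C)C)cc(O[Si](C(C)C)(C(C)C)C(C)C)c1
F12 | step 4 | 12-[3,5-bis(triisopropylsilyloxy)phenyl]dodec-4-yn-1-ol | OCCCC#CCCCCCCCc1cc(O[Si](C(C)C)(C(C)C)C(C)C)cc(O[Si](C(C)C)(C(C)C)C(C)C)c1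
F13 | step 4 | (4Z)-12-[3,5-bis(triisopropylsilyloxy)phenyl]dodec-4-en-1-ol | OCCC/C=C\CCCCCCCc1cc(O[Si](C(C)C)(C(C)C)C(C)C)cc(O[Si](C(C)C)(C(C)C)C(C)C)c1
A1 | alternative 1 | α-linolenic acid, (9Z,12Z,15Z)-octadeca-9,12,15-trienoic acid | CC/C=C\C/C=C\C/C=C\CCCCCCCC(=O)O
A2 | alternative 1 | (9Z,13S,15Z)-13-hydroxyoctadeca-9,15-dienoic acid | CC/C=C\C[C@@H](O)CC/C=C\CCCCCCCC(=O)O
A3 | alternative 1 | (3E,12Z,16S,18Z)-16-hydroxyhenicosa-3,12,18-trien-2-one | CC/C=C\C[C@@H](O)CC/C=C\CCCCCCC/C=C/C(C)=O
A4 | alternative 2 | leaf alcohol, (3Z)-hex-3-en-1-ol | CC/C=C\CCO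
A5 | alternative 2 | (3Z)-hex-3-en-1-yl N,N-diisopropylcarbamate | CC/C=C\CCOC(=O)N(C(C)C)C(C)C
A6 | alternative 2 | 2-{(3Z)-11-[3,5-bis(methoxymethoxy)phenyl]undec-3-en-1-yl}-4,4,5,5-tetramethyl-1,3,2-dioxaborolane | CC1(C)OB(CC/C=C\CCCCCCCc2cc(OCOC)cc(OCOC)c2)OC1(C)C
A7 | alternative 2 | 2-[(3Z,6S,9Z)-17-[3,5-bis(methoxymethoxy)phenyl]heptadeca-3,9-dien-6-yl]-4,4,5,5-tetramethyl-1,3,2-dioxaborolane | CC/C=C\C[C@@H](B1OC(C)(C)C(C)(C)O1)CC/C=C\CCCCCCCc2cc(OCOC)cc(OCOC)c2
A8 | alternative 3 | 1-(7-bromoheptyl)-3,5-bis(methoxymethoxy)benzene | BrCCCCCCCc1cc(OCOC)cc(OCOC)c1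
A9 | alternative 3 | lithium bis{7-[3,5-bis(methoxymethoxy)phenyl]heptyl}cuprate | [Li+].COCOc1cc(OCOC)cc(CCCCCCC[Cu-]CCCCCCCc2cc(OCOC)cc(OCOC)c2)c1
A10 | alternative 3 | acetylene | C#C
A11 | alternative 3 | tert-butyl{[(3R,5Z)-1-iodooct-5-en-3-yl]oxy}dimethylsilane | CC/C=C\C[C@@H](O[Si](C)(C)C(C)(C)C)CCI
A12 | alternative 3 | tert-butyl{[(3Z,6S,9Z)-17-[3,5-bis(methoxymethoxy)phenyl]heptadeca-3,9-dien-6-yl]oxy}dimethylsilane | CC/C=C\C[C@@H](O[Si](C)(C)C(C)(C)C)CC/C=C\CCCCCCCc1cc(OCOC)cc(OCOC)c1
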